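**Retrosynthetic overview**

1. Labels: C7 is the ring quaternary carbon, C8/C9 and C12/C13 are CH2 groups, C10/C11 the epoxide carbons, C14 the carbinol carbon. The route rests on the C10–C11 epoxide being the oxide of an E-trisubstituted olefin in the flexible C8–C13 chain of the 15-membered lactone ring; it is opened retrosynthetically to the E-C10=C11 olefin (Shi epoxidation), and that olefin to a seco diene by stereoretentive molybdenum ring-closing metathesis (vinyl at C10, (E)-ethylidene terminus at C11).
2. The seco diene is cut at the benzylic C–aryl bond: Negishi coupling of an (iodomethyl)bromocyclohexane with an iodoaryl ester that already carries the C11–C15 alcohol part.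
3. The bromocyclohexane comes from a catalytic enantioselective bromonium cyclisation of a geranyl-type tert-butyl carbonate (geranyl acetate extended by an allyl group at its E-methyl terminus); the carbonate traps the cation, and the resulting equatorial tertiary alcohol is dehydrated to the exocyclic methylene.
4. The alcohol part comes from (S)-α-hydroxy-γ-butyrolactone (malic acid pool): MeMgBr addition, then Negishi coupling with (E)-2-bromobut-2-ene; it is esterified with 3-iodo-4-silyloxybenzoic acid.
5. Ring order: cyclohexane (with a temporary fused carbonate ring) → 15-membered macrolactone → epoxide.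

Key step: step 18

Assumption: the enantiomer of the thiophosphoramide catalyst that delivers the (6S)-bromide in step 5 is used; if the sense of induction is opposite to that expected, the other catalyst enantiomer is taken.

**Route**

Step 1
Reactants: 1 geranyl acetate [(2E)-3,7-dimethylocta-2,6-dien-1-yl acetate]
Product: 2 (2E,6E)-8-hydroxy-3,7-dimethylocta-2,6-dien-1-yl acetate
Conditions: SeO2 (0.2 equiv), t-BuOOH (3 equiv), salicylic acid (0.1 equiv), CH2Cl2, 0 °C → rt
Reagents that add atoms: tert-butyl hydroperoxide, CC(C)(C)OO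
Why: Riley allylic oxidation (ene reaction then [2,3]-sigmatropic shift) attacks the (E)-methyl group of the electron-richer distal olefin, the proximal olefin being deactivated by the allylic acetate, so the (6E)-allylic alcohol should result.

Step 2
Reactants: 2 (2E,6E)-8-hydroxy-3,7-dimethylocta-2,6-dien-1-yl acetate
Product: 3 (2E,6E)-8-bromo-3,7-dimethylocta-2,6-dien-1-yl acetate
Conditions: CBr4, PPh3, CH2Cl2, 0 °C
Reagents that add atoms: carbon tetrabromide, BrC(Br)(Br)Br
Why: Appel reaction; bromide displaces the primary allylic alkoxyphosphonium ion in an SN2 step that leaves both E olefins untouched.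

Step 3
Reactants: 3 (2E,6E)-8-bromo-3,7-dimethylocta-2,6-dien-1-yl acetate
Product: 4 (2E,6E)-3,7-dimethylundeca-2,6,10-trien-1-ol
Conditions: allylMgBr (3.5 equiv), THF, −78 → 0 °C; aq. NH4Cl
Reagents that add atoms: allylmagnesium bromide, C=CC[Mg]Br
Why: SN2 coupling of the primary allylic bromide with the allyl Grignard reagent builds the but-3-enyl arm with the (6E) geometry retained, and the excess reagent cleaves the acetate in the same flask; any SN2′ isomer should be minor and separable.

Step 4
Reactants: 4 (2E,6E)-3,7-dimethylundeca-2,6,10-trien-1-ol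
Product: 5 tert-butyl (2E,6E)-3,7-dimethylundeca-2,6,10-trien-1-yl carbonate
Conditions: Boc2O, DMAP (0.1 equiv), CH2Cl2, 0 °C → rt
Reagents that add atoms: di-tert-butyl dicarbonate, CC(C)(C)OC(=O)OC(=O)OC(C)(C)C
Why: DMAP-catalysed acylation of the primary alcohol installs the carbonate that will terminate the cyclisation; a carbonate terminus is chosen because termination by proton loss would give mainly endocyclic olefins.

Step 5
Reactants: 5 tert-butyl (2E,6E)-3,7-dimethylundeca-2,6,10-trien-1-yl carbonate
Product: 6 (4aR,5S,6S,8aS)-6-bromo-5-(but-3-en-1-yl)-5,8a-dimethylhexahydro-4H-1,3-benzodioxin-2-one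
Conditions: chiral 3,3'-diaryl-BINOL-derived thiophosphoramide (10 mol%), 1,3-dibromo-5,5-dimethylhydantoin (DBDMH, 1.1 equiv), toluene/CH2Cl2, −90 °C
Reagents that add atoms: 1,3-dibromo-5,5-dimethylhydantoin, CC1(C)N(Br)C(=O)N(Br)C1=O
Why: Catalytic enantioselective bromonium-induced polyene cyclisation: the chiral Lewis base passes Br+ to one face of the distal trisubstituted olefin (the allylic-carbonate olefin and the vinyl group are less nucleophilic), the chair-like transition state gives anti addition across both E olefins (equatorial Br at C6, equatorial butenyl and axial methyl at C5, trans ring fusion), and the carbonate carbonyl traps the tertiary cation with loss of isobutene, so four stereocentres are set with the absolute sense fixed by the catalyst.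

Step 6
Reactants: 6 (4aR,5S,6S,8aS)-6-bromo-5-(but-3-en-1-yl)-5,8a-dimethylhexahydro-4H-1,3-benzodioxin-2-one
Product: 7 (1S,2R,3S,4S)-4-bromo-3-(but-3-en-1-yl)-2-(hydroxymethyl)-1,3-dimethylcyclohexan-1-ol
Conditions: K2CO3 (0.3 equiv), MeOH, 40 °C
Reagents that add atoms: none
Why: Base-catalysed transesterification of the cyclic carbonate with methanol frees the primary and the equatorial tertiary alcohol; the equatorial neopentyl bromide has neither an anti-periplanar hydrogen nor an open backside and should survive.

Step 7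
Reactants: 7 (1S,2R,3S,4S)-4-bromo-3-(but-3-en-1-yl)-2-(hydroxymethyl)-1,3-dimethylcyclohexan-1-ol
Product: 8 (1S,2S,3S,4S)-4-bromo-3-(but-3-en-1-yl)-2-(iodomethyl)-1,3-dimethylcyclohexan-1-ol
Conditions: I2, PPh3, imidazole, CH2Cl2, 0 °C → rt
Reagents that add atoms: iodine, II
Why: Appel-type iodination converts only the primary alcohol, the tertiary one being too hindered to form the alkoxyphosphonium ion.

Step 8
Reactants: 8 (1S,2S,3S,4S)-4-bromo-3-(but-3-en-1-yl)-2-(iodomethyl)-1,3-dimethylcyclohexan-1-ol
Product: 9 (1S,2S,3R)-1-bromo-2-(but-3-en-1-yl)-3-(iodomethyl)-2-methyl-4-methylidenecyclohexane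
Conditions: SOCl2, pyridine, CH2Cl2, −40 → 0 °C
Reagents that add atoms: none
Why: Dehydration through the chlorosulfite by an E2 pathway: the C–O bond of the equatorial tertiary alcohol has anti-periplanar hydrogens only on the geminal methyl group (the ring hydrogens are gauche), so the exocyclic methylene should be the main olefin.

Step 9
Reactants: 10 (S)-α-hydroxy-γ-butyrolactone [(3S)-3-hydroxyoxolan-2-one]
Product: 11 (3S)-4-methylpentane-1,3,4-triol
Conditions: MeMgBr (4 equiv), THF, 0 °C → rt; aq. NH4Cl
Reagents that add atoms: methylmagnesium bromide, C[Mg]Br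
Why: Double Grignard addition to the lactone carbonyl (after deprotonation of the hydroxyl group) gives the tertiary alcohol; the stereocentre is not involved and keeps its S configuration.

Step 10
Reactants: 11 (3S)-4-methylpentane-1,3,4-triol
Product: 12 2-[(4S)-2,2,5,5-tetramethyl-1,3-dioxolan-4-yl]ethan-1-ol
Conditions: 2,2-dimethoxypropane, PPTS (cat.), acetone, rt
Reagents that add atoms: 2,2-dimethoxypropane, COC(C)(C)OC
Why: Acid-catalysed acetalisation under thermodynamic control gives the five-membered dioxolane of the vicinal secondary/tertiary diol in preference to the six-membered acetal, leaving the primary alcohol free.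

Step 11
Reactants: 12 2-[(4S)-2,2,5,5-tetramethyl-1,3-dioxolan-4-yl]ethan-1-ol
Product: 13 (4S)-4-(2-iodoethyl)-2,2,5,5-tetramethyl-1,3-dioxolane
Conditions: I2, PPh3, imidazole, CH2Cl2, 0 °C → rt
Reagents that add atoms: iodine, II
Why: Appel-type iodination of the primary alcohol under neutral conditions that the acetonide tolerates.

Step 12
Reactants: 13 (4S)-4-(2-iodoethyl)-2,2,5,5-tetramethyl-1,3-dioxolane; 14 (E)-2-bromobut-2-ene
Product: 16 (4S)-2,2,5,5-tetramethyl-4-[(3E)-3-methylpent-3-en-1-yl]-1,3-dioxolane, via alkylzinc iodide 15 (not isolated)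
Conditions: Zn dust, LiCl, THF, 40 °C; then 14, Pd(OAc)2 (2 mol%), SPhos (4 mol%), THF, 25 → 40 °C
Reagents that add atoms: none
Why: Zinc insertion into the primary C–I bond followed by Negishi coupling (zerovalent palladium, oxidative addition into the alkenyl bromide with retention) joins C12 to C11 and carries the E geometry of 14 into the trisubstituted olefin.

Step 13
Reactants: 16 (4S)-2,2,5,5-tetramethyl-4-[(3E)-3-methylpent-3-en-1-yl]-1,3-dioxolane
Product: 17 (3S,6E)-2,6-dimethyloct-6-ene-2,3-diol
Conditions: AcOH/H2O (4:1), 40 °C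
Reagents that add atoms: none
Why: Mild aqueous acid hydrolyses the acetonide without protonating the trisubstituted olefin.

Step 14
Reactants: 18 4-hydroxy-3-iodobenzoic acid
Product: 20 3-iodo-4-[(triisopropylsilyl)oxy]benzoic acid, via bis-silylated ester 19 (not isolated)
Conditions: TIPSCl (2.4 equiv), imidazole, DMF, rt; then K2CO3, MeOH/H2O, 0 °C; 1 M HCl work-up
Reagents that add atoms: triisopropylsilyl chloride, CC(C)[Si](Cl)(C(C)C)C(C)C
Why: Silylation of both acidic groups followed by selective hydrolysis of the labile silyl ester leaves the phenol as a TIPS ether, chosen because it should withstand the basic epoxidation buffer of step 19.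

Step 15
Reactants: 20 3-iodo-4-[(triisopropylsilyl)oxy]benzoic acid; 17 (3S,6E)-2,6-dimethyloct-6-ene-2,3-diol
Product: 21 (3S,6E)-2-hydroxy-2,6-dimethyloct-6-en-3-yl 3-iodo-4-[(triisopropylsilyl)oxy]benzoate
Conditions: DIC, DMAP (0.3 equiv), CH2Cl2, 0 °C → rt
Reagents that add atoms: none
Why: Steglich esterification acylates the secondary alcohol selectively, the tertiary alcohol being unreactive towards the acylpyridinium ion; the carbinol stereocentre is not touched.

Step 16
Reactants: 21 (3S,6E)-2-hydroxy-2,6-dimethyloct-6-en-3-yl 3-iodo-4-[(triisopropylsilyl)oxy]benzoate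
Product: 22 (3S,6E)-2,6-dimethyl-2-[(triethylsilyl)oxy]oct-6-en-3-yl 3-iodo-4-[(triisopropylsilyl)oxy]benzoate
Conditions: TESOTf, 2,6-lutidine, CH2Cl2, −78 → 0 °C
Reagents that add atoms: triethylsilyl trifluoromethanesulfonate, CC[Si](CC)(CC)OS(=O)(=O)C(F)(F)F
Why: A silyl triflate with a hindered base silylates the tertiary alcohol and removes the last protic group before the molybdenum step.

Step 17
Reactants: 9 (1S,2S,3R)-1-bromo-2-(but-3-en-1-yl)-3-(iodomethyl)-2-methyl-4-methylidenecyclohexane; 22 (3S,6E)-2,6-dimethyl-2-[(triethylsilyl)oxy]oct-6-en-3-yl 3-iodo-4-[(triisopropylsilyl)oxy]benzoate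
Product: 24 seco diene (3S,6E)-2,6-dimethyl-2-[(triethylsilyl)oxy]oct-6-en-3-yl 3-{[(1R,2S,3S)-3-bromo-2-(but-3-en-1-yl)-2-methyl-6-methylidenecyclohexyl]methyl}-4-[(triisopropylsilyl)oxy]benzoate, via alkylzinc iodide 23 (not isolated)
Conditions: Zn dust, LiCl, THF, 25 °C; then 22, Pd(OAc)2 (5 mol%), SPhos (10 mol%), THF/NMP, 40 °C
Reagents that add atoms: none
Why: Zinc inserts into the primary C–I bond in preference to the hindered secondary C–Br bond, and the alkylzinc iodide undergoes Negishi sp3–sp2 coupling with the aryl iodide, forming the benzylic C–aryl bond without touching a stereocentre.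

Step 18
Reactants: 24 seco diene (vinyl group at C10; (E)-ethylidene terminus at C11; aryl TIPS ether; tertiary TES ether)
Product: 25 bis-silylated 15-membered macrolactone with the (10E)-C10=C11 trisubstituted ring olefin
Conditions: Mo(NC6F5)(CHCMe2Ph)(2,5-Me2NC4H2)[O-2,6-(2,4,6-iPr3C6H2)2C6H3] (10 mol%), toluene, 1 mM, 22 → 40 °C, 100 Torr
Reagents that add atoms: none
Why: The Mo alkylidene initiates at the terminal vinyl group and the new alkylidene adds across the (E)-trisubstituted olefin so that its carbon (C10) bonds to C11; cycloreversion of the metallacyclobutane expels Mo=CHCH3 (released as propene on turnover) and forms the C10=C11 bond, closing the 15-membered lactone ring by macrocyclic ring-closing metathesis. The closest known reaction type is stereoretentive macrocyclic ring-closing metathesis to E- or Z-trisubstituted olefins with molybdenum monoaryloxide pyrrolide catalysts. No stereocentre is formed; the only stereochemical element is the E geometry, which is carried over from the E olefin of 24 because the substituents of the metallacyclobutane keep their relative orientation between the olefin that enters and the olefin that leaves. The step needs ring closure to win over oligomerisation (1 mM, slow addition) and metathesis at the vinyl/ethylidene pair only: the exocyclic methylene is 1,1-disubstituted and flanked by two ring carbons, and closure onto it would give a bridgehead olefin, so it should stay untouched. Reduced pressure removes propene and ethylene and keeps the short-lived methylidene complex at a low level; both hydroxyl groups are silylated because the catalyst does not tolerate protic groups.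

Step 19
Reactants: 25 bis-silylated (10E)-macrolactone
Product: 26 bis-silylated bromophycolide F [(10S,11S)-epoxide]
Conditions: ent-Shi ketone (1,2:4,5-di-O-isopropylidene-β-L-erythro-2,3-hexodiulo-2,6-pyranose, 0.5 equiv), Oxone (2KHSO5·KHSO4·K2SO4), K2CO3, Bu4NHSO4 (cat.), MeCN/DMM/aq. Na2B4O7–Na2EDTA buffer (pH 10.5), 0 °C
Reagents that add atoms: potassium peroxymonosulfate (from Oxone), [K+].[O-]S(=O)(=O)OO
Why: Shi epoxidation: the dioxirane of the L-series ketone transfers oxygen through the spiro transition state to the face of the E-trisubstituted olefin that gives the (10S,11S)-epoxide, and the electron-poorer, hindered 1,1-disubstituted exocyclic olefin should react much more slowly.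

Step 20
Reactants: 26 bis-silylated bromophycolide F
Product: 27 bromophycolide F
Conditions: TBAF (3 equiv), AcOH (3 equiv), THF, 0 °C → rt
Reagents that add atoms: none
Why: Buffered fluoride cleaves the aryl and the tertiary silyl ether; the near-neutral medium should avoid opening of the epoxide by the freed tertiary alcohol and migration of the benzoate.

**Compound list**

1 | geranyl acetate, (2E)-3,7-dimethylocta-2,6-dien-1-yl acetate | CC(=O)OC/C=C(\C)CCC=C(C)C | starting material
2 | (2E,6E)-8-hydroxy-3,7-dimethylocta-2,6-dien-1-yl acetate | CC(=O)OC/C=C(\C)CC/C=C(\C)CO | intermediate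
3 | (2E,6E)-8-bromo-3,7-dimethylocta-2,6-dien-1-yl acetate | CC(=O)OC/C=C(\C)CC/C=C(\C)CBr | intermediate
4 | (2E,6E)-3,7-dimethylundeca-2,6,10-trien-1-ol | OC/C=C(\C)CC/C=C(\C)CCC=C | intermediate
5 | tert-butyl (2E,6E)-3,7-dimethylundeca-2,6,10-trien-1-yl carbonate | CC(C)(C)OC(=O)OC/C=C(\C)CC/C=C(\C)CCC=C | intermediate
6 | (4aR,5S,6S,8aS)-6-bromo-5-(but-3-en-1-yl)-5,8a-dimethylhexahydro-4H-1,3-benzodioxin-2-one (trans-fused cyclic carbonate) | O=C1OC[C@H]2[C@](C)(CCC=C)[C@@H](Br)CC[C@]2(C)O1 | intermediate
7 | (1S,2R,3S,4S)-4-bromo-3-(but-3-en-1-yl)-2-(hydroxymethyl)-1,3-dimethylcyclohexan-1-ol | OC[C@H]1[C@](C)(CCC=C)[C@@H](Br)CC[C@]1(C)O | intermediate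
8 | (1S,2S,3S,4S)-4-bromo-3-(but-3-en-1-yl)-2-(iodomethyl)-1,3-dimethylcyclohexan-1-ol | IC[C@H]1[C@](C)(CCC=C)[C@@H](Br)CC[C@]1(C)O | intermediate
9 | (1S,2S,3R)-1-bromo-2-(but-3-en-1-yl)-3-(iodomethyl)-2-methyl-4-methylidenecyclohexane | C=C1CC[C@H](Br)[C@@](C)(CCC=C)[C@@H]1CI | intermediate
10 | (S)-α-hydroxy-γ-butyrolactone, (3S)-3-hydroxyoxolan-2-one | O[C@H]1CCOC1=O | starting material
11 | (3S)-4-methylpentane-1,3,4-triol | O[C@@H](CCO)C(C)(C)O | intermediate
12 | 2-[(4S)-2,2,5,5-tetramethyl-1,3-dioxolan-4-yl]ethan-1-ol | OCC[C@@H]1OC(C)(C)OC1(C)C | intermediate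
13 | (4S)-4-(2-iodoethyl)-2,2,5,5-tetramethyl-1,3-dioxolane | ICC[C@@H]1OC(C)(C)OC1(C)C | intermediate
14 | (E)-2-bromobut-2-ene | C/C=C(\C)Br | starting material
15 | {2-[(4S)-2,2,5,5-tetramethyl-1,3-dioxolan-4-yl]ethyl}zinc iodide | I[Zn]CC[C@@H]1OC(C)(C)OC1(C)C | intermediate
16 | (4S)-2,2,5,5-tetramethyl-4-[(3E)-3-methylpent-3-en-1-yl]-1,3-dioxolane | C/C=C(\C)CC[C@@H]1OC(C)(C)OC1(C)C | intermediate
17 | (3S,6E)-2,6-dimethyloct-6-ene-2,3-diol | O[C@@H](CC/C(C)=C/C)C(C)(C)O | intermediate
18 | 4-hydroxy-3-iodobenzoic acid | OC(=O)c1ccc(O)c(I)c1 | starting material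
19 | triisopropylsilyl 3-iodo-4-[(triisopropylsilyl)oxy]benzoate | CC(C)[Si](C(C)C)(C(C)C)OC(=O)c1ccc(O[Si](C(C)C)(C(C)C)C(C)C)c(I)c1 | intermediate
20 | 3-iodo-4-[(triisopropylsilyl)oxy]benzoic acid | OC(=O)c1ccc(O[Si](C(C)C)(C(C)C)C(C)C)c(I)c1 | intermediate
21 | (3S,6E)-2-hydroxy-2,6-dimethyloct-6-en-3-yl 3-iodo-4-[(triisopropylsilyl)oxy]benzoate | O=C(O[C@@H](CC/C(C)=C/C)C(C)(C)O)c1ccc(O[Si](C(C)C)(C(C)C)C(C)C)c(I)c1 | intermediate
22 | (3S,6E)-2,6-dimethyl-2-[(triethylsilyl)oxy]oct-6-en-3-yl 3-iodo-4-[(triisopropylsilyl)oxy]benzoate | O=C(O[C@@H](CC/C(C)=C/C)C(C)(C)O[Si](CC)(CC)CC)c1ccc(O[Si](C(C)C)(C(C)C)C(C)C)c(I)c1 | intermediate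
23 | {[(1R,2S,3S)-3-bromo-2-(but-3-en-1-yl)-2-methyl-6-methylidenecyclohexyl]methyl}zinc iodide | C=C1CC[C@H](Br)[C@@](C)(CCC=C)[C@@H]1C[Zn]I | intermediate
24 | seco diene: (3S,6E)-2,6-dimethyl-2-[(triethylsilyl)oxy]oct-6-en-3-yl 3-{[(1R,2S,3S)-3-bromo-2-(but-3-en-1-yl)-2-methyl-6-methylidenecyclohexyl]methyl}-4-[(triisopropylsilyl)oxy]benzoate | C=C1CC[C@H](Br)[C@@](C)(CCC=C)[C@@H]1Cc1cc(ccc1O[Si](C(C)C)(C(C)C)C(C)C)C(=O)O[C@@H](CC/C(C)=C/C)C(C)(C)O[Si](CC)(CC)CC | intermediate
25 | bis-silylated 10,11-deoxy macrolactone: 15-membered lactone with (10E)-C10=C11 olefin, aryl TIPS ether, C15 TES ether, ring stereocentres as in 24 | C=C1CC[C@H](Br)[C@@]2(C)CC/C=C(\C)CC[C@@H](C(C)(C)O[Si](CC)(CC)CC)OC(=O)c3ccc(O[Si](C(C)C)(C(C)C)C(C)C)c(c3)C[C@H]12 | intermediate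
26 | bis-silylated bromophycolide F: (10S,11S)-epoxide of 25 | C=C1CC[C@H](Br)[C@@]2(C)CC[C@@H]3O[C@@]3(C)CC[C@@H](C(C)(C)O[Si](CC)(CC)CC)OC(=O)c3ccc(O[Si](C(C)C)(C(C)C)C(C)C)c(c3)C[C@H]12 | intermediate
27 | bromophycolide F | C=C1CC[C@H](Br)[C@@]2(C)CC[C@@H]3O[C@@]3(C)CC[C@@H](C(C)(C)O)OC(=O)c3ccc(O)c(c3)C[C@H]12 | target

**Step count and risks**

Total step count: 20. Longest linear sequence: 12 steps (steps 1–8, then 17–20).

Steps most likely to fail:

1. Step 5 (bromonium cyclisation). What may go wrong: transfer of Br+ with too little facial discrimination, because the distal olefin now carries a methyl and a butenyl group instead of two methyl groups, or Br+ transfer to the vinyl group, so that the bromocyclohexane is formed in low enantiomeric purity. Fallback (resolution instead of asymmetric catalysis), from 5 back to 7: 5 is cyclised without asymmetric induction using Et2SBr·SbCl5Br (MeNO2, −25 °C), which should give 6 together with its enantiomer ent-6 F1. Methanolysis as in step 6 gives 7 together with ent-7 F2. A lipase-catalysed acylation of the primary alcohol (lipase from Burkholderia cepacia, vinyl acetate, t-BuOMe) then resolves the pair. If ent-7 reacts faster, it is removed as the primary acetate of ent-7 F3 and 7 is recovered directly. If 7 reacts faster, the primary acetate of 7 F4 is separated from F2 and methanolysed (K2CO3, MeOH) to 7.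

2. Step 18 (ring-closing metathesis). What may go wrong: ethylene release from the terminal vinyl group builds up the Mo methylidene complex, which decomposes the catalyst and opens a non-stereoretentive pathway; oligomerisation may compete with ring closure. Fallback (methylene capping, same bond formed), from 24 back to 25: 24 is first treated with excess (Z)-but-2-ene and the same Mo catalyst, which should convert the vinyl group into a (Z)-prop-1-enyl group, giving the capped seco diene F5. After removal of the butene, F5 is cyclised at 1 mM under reduced pressure; the ring closure then runs between two internal olefins, releases but-2-ene and does not pass through the methylidene complex.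

3. Step 19 (epoxidation). What may go wrong: the conformation of the macrocycle overrides the ketone-derived dioxirane so that oxygen is delivered to the wrong face, or the exocyclic methylene is oxidised as well. Fallback (substrate control instead of catalyst control), from 25 back to 26: peracid epoxidation (mCPBA, NaHCO3, CH2Cl2, −20 °C), in which the electron-rich trisubstituted ring olefin should react first and the peracid should attack the outer face of the ring olefin. 26 would be separated from the (10R,11R)-epoxide diastereomer F6.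

**Further compounds**

F1 | step 5 | ent-6, (4aS,5R,6R,8aR)-6-bromo-5-(but-3-en-1-yl)-5,8a-dimethylhexahydro-4H-1,3-benzodioxin-2-one | O=C1OC[C@@H]2[C@@](C)(CCC=C)[C@H](Br)CC[C@@]2(C)O1
F2 | step 5 | ent-7, (1R,2S,3R,4R)-4-bromo-3-(but-3-en-1-yl)-2-(hydroxymethyl)-1,3-dimethylcyclohexan-1-ol | OC[C@@H]1[C@@](C)(CCC=C)[C@H](Br)CC[C@@]1(C)O
F3 | step 5 | primary acetate of ent-7 | CC(=O)OC[C@@H]1[C@@](C)(CCC=C)[C@H](Br)CC[C@@]1(C)O
F4 | step 5 | primary acetate of 7 | CC(=O)OC[C@H]1[C@](C)(CCC=C)[C@@H](Br)CC[C@]1(C)O
F5 | step 18 | capped seco diene: 24 with a (Z)-pent-3-en-1-yl arm in place of the but-3-en-1-yl arm | C=C1CC[C@H](Br)[C@@](C)(CC/C=C\C)[C@@H]1Cc1cc(ccc1O[Si](C(C)C)(C(C)C)C(C)C)C(=O)O[C@@H](CC/C(C)=C/C)C(C)(C)O[Si](CC)(CC)CC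
F6 | step 19 | (10R,11R)-epoxide diastereomer of 26 | C=C1CC[C@H](Br)[C@@]2(C)CC[C@H]3O[C@]3(C)CC[C@@H](C(C)(C)O[Si](CC)(CC)CC)OC(=O)c3ccc(O[Si](C(C)C)(C(C)C)C(C)C)c(c3)C[C@H]12
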